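**Retrosynthetic overview**

1. Target 13 is an isoflavone with no stereocentre: ring A (benzo ring, 7-prenyloxy, 8-methoxy), ring C (pyranone O1–C2–C3–C4) and ring B (4-methoxyphenyl on C3).
2. The strategy rests on the O1–C2 unit of ring C. C2 is a CH on the aryl oxygen O1, and O1 sits on C8a, ortho to the C4a that carries the C4 carbonyl. A 2-methoxyaryl ketone already holds this aryl–O–C unit, so its methyl carbon can become C2.
3. C2=C3 is taken back to isoflavanone 10 (enolate dehydrogenation). C2–C3 is taken back to the α-aryl-α-diazoketone 9 (dirhodium carbenoid insertion into the O1–CH3 group, closing ring C).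
4. 9 comes from deoxybenzoin 8 by diazo transfer; 8 from aldehyde 5 and the 4-methoxybenzyl Grignard reagent 6 (addition, oxidation); 5 from 2,3,4-trihydroxybenzaldehyde 1 (O4 prenylation, then methylation of O2 and O3 with two equivalents of methyl iodide).
5. Rings A and B are bought with 1 and 6; ring C is the only ring formed (step 6).

Key step: step 6

Remark: isoflavone numbering (O1, C2, C3, C4, C4a, C5 to C8, C8a) is used for these atoms in the open-chain precursors as well. Compounds 7, 10 and 12 are racemic. Reagent 6 is taken as the commercial THF solution.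

**Step 1**
Reactants: 1 2,3,4-trihydroxybenzaldehyde; 2 prenyl bromide (1-bromo-3-methylbut-2-ene)
Product: 3 2,3-dihydroxy-4-(3-methylbut-2-enyloxy)benzaldehyde
Conditions: NaHCO3 (1.5 equiv), 2 (1.05 equiv), DMF, 40 °C, N2
Reagents that add atoms: none
Why: Williamson ether synthesis under bicarbonate control, in which only the O4 hydroxyl (para to the formyl group, not hydrogen-bonded) is acidic enough to be ionised, while the O2 hydroxyl is tied to the aldehyde by a hydrogen bond and the O3 hydroxyl is the least acidic, so SN2 attack on the primary allylic bromide should take place at O4.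

**Step 2**
Reactants: 3 2,3-dihydroxy-4-(3-methylbut-2-enyloxy)benzaldehyde; 4 methyl iodide (two equivalents are consumed, one per hydroxyl)
Product: 5 2,3-dimethoxy-4-(3-methylbut-2-enyloxy)benzaldehyde
Conditions: MeI (4 equiv), K2CO3 (3 equiv), DMF, 40 °C, closed flask
Reagents that add atoms: methyl iodide (the second equivalent, which supplies the second O-methyl group), CI
Why: twofold Williamson O-methylation, in which one molecule of methyl iodide alkylates the O3 phenoxide and a second one the hydrogen-bonded O2 phenoxide under excess reagent and carbonate in DMF, while the aldehyde and the prenyl ether are inert.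

**Step 3**
Reactants: 5 2,3-dimethoxy-4-(3-methylbut-2-enyloxy)benzaldehyde; 6 4-methoxybenzylmagnesium chloride
Product: 7 1-[2,3-dimethoxy-4-(3-methylbut-2-enyloxy)phenyl]-2-(4-methoxyphenyl)ethanol (racemic)
Conditions: 6 (1.3 equiv), THF, −20 °C to 0 °C; then aq. NH4Cl
Reagents that add atoms: none
Why: Grignard 1,2-addition to an aldehyde that has no α-hydrogen; the carbinol centre forms racemic and is removed by the oxidation in step 4.

**Step 4**
Reactants: 7 1-[2,3-dimethoxy-4-(3-methylbut-2-enyloxy)phenyl]-2-(4-methoxyphenyl)ethanol
Product: 8 1-[2,3-dimethoxy-4-(3-methylbut-2-enyloxy)phenyl]-2-(4-methoxyphenyl)ethanone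
Conditions: Dess–Martin periodinane (1.3 equiv), CH2Cl2, 0 °C to rt
Reagents that add atoms: none
Why: Dess–Martin oxidation of a secondary benzylic alcohol by ligand exchange at hypervalent iodine and loss of the carbinol hydrogen, under near-neutral conditions that leave the prenyl alkene, the allylic ether and the electron-rich rings untouched.

**Step 5**
Reactants: 8 1-[2,3-dimethoxy-4-(3-methylbut-2-enyloxy)phenyl]-2-(4-methoxyphenyl)ethanone
Product: 9 2-diazo-1-[2,3-dimethoxy-4-(3-methylbut-2-enyloxy)phenyl]-2-(4-methoxyphenyl)ethanone
Conditions: 4-acetamidobenzenesulfonyl azide (1.3 equiv), DBU (1.5 equiv), MeCN, 0 °C to rt, dark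
Reagents that add atoms: 4-acetamidobenzenesulfonyl azide, CC(=O)Nc1ccc(cc1)S(=O)(=O)N=[N+]=[N-]
Why: Regitz diazo transfer, in which DBU forms the enolate of the benzylic methylene (activated by the ketone and the anisyl ring), the enolate adds to the terminal azide nitrogen and the triazene collapses to the α-aryl-α-diazoketone and the sulfonamide.

**Step 6**
Reactants: 9 2-diazo-1-[2,3-dimethoxy-4-(3-methylbut-2-enyloxy)phenyl]-2-(4-methoxyphenyl)ethanone
Product: 10 8-methoxy-3-(4-methoxyphenyl)-7-(3-methylbut-2-enyloxy)chroman-4-one (8,4'-dimethoxy-7-prenyloxyisoflavanone, racemic at C3)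
Conditions: Rh2(OAc)4 (2 mol %), dry CH2Cl2, 4 Å MS, reflux, slow syringe-pump addition of 9 (final about 0.005 M)
Reagents that add atoms: none
Why: Proposed new method: Rh2(OAc)4 should expel N2 from 9 to give a dirhodium carbenoid at C3 that carries a donor (the 4-methoxyphenyl ring) and an acceptor (the C4 ketone), and this carbon inserts into one C–H bond of the methyl group on O1 through a concerted, hydride-transfer-like three-centre transition state, forming the C2–C3 bond. The closest known reaction type is the dirhodium-catalysed intramolecular C–H insertion of 2-alkoxyphenyl diazoketones next to the ether oxygen, which gives chroman-4-ones, supported by the known insertion of donor–acceptor carbenoids into C–H bonds of methyl ethers; not yet shown is the combination of a primary O–CH3 site and an α-aryl diazoketone. Ring C closes as a six-membered ring by 1,6 C–H insertion, the ring being made of C3, C4, C4a, C8a, O1 and C2, and the lone pair on O1 stabilises the positive charge that builds up on C2. C3 becomes a stereocentre without any controlling element, so 10 is racemic, which is accepted because step 7 turns C3 into an sp2 carbon. The selectivity needed is insertion over (a) attack of the carbenoid on O1 to a five-membered oxonium ylide followed by a 1,2-methyl shift, (b) cyclopropanation of the prenyl alkene of a second molecule or carbene dimerisation, and (c) O–H insertion of water. The substrate and set-up secure it as follows: the ortho methoxy methyl is the only C–H site within reach, the prenyl alkene is para to the ketone and out of reach of its own carbenoid, ylide formation at an aryl ether oxygen is reversible and a methyl group migrates slowly, the donor aryl group tempers the carbenoid, and slow addition at high dilution over molecular sieves holds back the bimolecular paths.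

**Step 7**
Reactants: 10 8-methoxy-3-(4-methoxyphenyl)-7-(3-methylbut-2-enyloxy)chroman-4-one
Product: 13 8-methoxy-3-(4-methoxyphenyl)-7-(3-methylbut-2-enyloxy)chromen-4-one (the target), via lithium enolate 11 (not isolated), via sulfilimine adduct 12 (not isolated)
Conditions: LiN(iPr)2 (1.1 equiv), THF, −78 °C, 20 min; then N-tert-butylbenzenesulfinimidoyl chloride (1.2 equiv), −78 °C, 30 min
Reagents that add atoms: none
Why: Mukaiyama dehydrogenation, in which the only possible enolate (C3) attacks sulfur with loss of chloride and the C3 sulfilimine undergoes syn elimination through a five-membered transition state, its nitrogen taking a C2 hydrogen, so that C2=C3 forms in conjugation with the C4 ketone and ring B, the prenyl alkene meets no oxidant and the racemic C3 centre disappears.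

**Compound list**

1 | 2,3,4-trihydroxybenzaldehyde | O=Cc1ccc(O)c(O)c1O | starting material
2 | prenyl bromide (1-bromo-3-methylbut-2-ene) | CC(C)=CCBr | starting material
3 | 2,3-dihydroxy-4-(3-methylbut-2-enyloxy)benzaldehyde | O=Cc1ccc(OCC=C(C)C)c(O)c1O | intermediate
4 | methyl iodide | CI | starting material
5 | 2,3-dimethoxy-4-(3-methylbut-2-enyloxy)benzaldehyde | O=Cc1ccc(OCC=C(C)C)c(OC)c1OC | intermediate
6 | 4-methoxybenzylmagnesium chloride (commercial solution in THF) | COc1ccc(C[Mg]Cl)cc1 | starting material
7 | 1-[2,3-dimethoxy-4-(3-methylbut-2-enyloxy)phenyl]-2-(4-methoxyphenyl)ethanol, racemic | COc1ccc(CC(O)c2ccc(OCC=C(C)C)c(OC)c2OC)cc1 | intermediate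
8 | 1-[2,3-dimethoxy-4-(3-methylbut-2-enyloxy)phenyl]-2-(4-methoxyphenyl)ethanone | COc1ccc(CC(=O)c2ccc(OCC=C(C)C)c(OC)c2OC)cc1 | intermediate
9 | 2-diazo-1-[2,3-dimethoxy-4-(3-methylbut-2-enyloxy)phenyl]-2-(4-methoxyphenyl)ethanone | COc1ccc(C(=[N+]=[N-])C(=O)c2ccc(OCC=C(C)C)c(OC)c2OC)cc1 | intermediate
10 | 8-methoxy-3-(4-methoxyphenyl)-7-(3-methylbut-2-enyloxy)chroman-4-one, racemic at C3 | COc1ccc(C2COc3c(OC)c(OCC=C(C)C)ccc3C2=O)cc1 | intermediate
11 | lithium 8-methoxy-3-(4-methoxyphenyl)-7-(3-methylbut-2-enyloxy)-2H-chromen-4-olate (lithium enolate of 10, not isolated) | COc1ccc(C2=C(O[Li])c3ccc(OCC=C(C)C)c(OC)c3OC2)cc1 | intermediate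
12 | 3-(N-tert-butyl-S-phenylsulfinimidoyl)-8-methoxy-3-(4-methoxyphenyl)-7-(3-methylbut-2-enyloxy)chroman-4-one (sulfilimine adduct, stereoisomer mixture, not isolated) | COc1ccc(C2(S(=NC(C)(C)C)c3ccccc3)COc3c(OC)c(OCC=C(C)C)ccc3C2=O)cc1 | intermediate
13 | 8-methoxy-3-(4-methoxyphenyl)-7-(3-methylbut-2-enyloxy)chromen-4-one (8,4'-dimethoxy-7-prenyloxyisoflavone), no stereocentre | COc1ccc(-c2coc3c(OC)c(OCC=C(C)C)ccc3c2=O)cc1 | target

**Step count**

Total steps: 7. Longest linear sequence: 7 steps (1 to 13).

**Steps most likely to fail**

Step 6 (carries the label). The carbenoid may be consumed before it inserts into the primary C–H bond: capture by the O1 lone pair with rearrangement of the ylide, or reaction with a second molecule. The fallback uses known chemistry and brings C2 in as a one-carbon electrophile instead of by C–H insertion. It sets out from 3 and returns to the route at 13. The dianion of 3 (NaH 2.2 equiv, DMSO, rt) is treated with MeI (1.0 equiv); the non-chelated, more nucleophilic O3 phenoxide should react and give 2-hydroxy-3-methoxy-4-(3-methylbut-2-enyloxy)benzaldehyde F1. Excess 6 in THF should add to the aldehyde and give 1-[2-hydroxy-3-methoxy-4-(3-methylbut-2-enyloxy)phenyl]-2-(4-methoxyphenyl)ethanol F2. MnO2 in CH2Cl2 should oxidise the benzylic alcohol to 1-[2-hydroxy-3-methoxy-4-(3-methylbut-2-enyloxy)phenyl]-2-(4-methoxyphenyl)ethanone F3. Heating with N,N-dimethylformamide dimethyl acetal in toluene at 90 °C should give 3-(dimethylamino)-1-[2-hydroxy-3-methoxy-4-(3-methylbut-2-enyloxy)phenyl]-2-(4-methoxyphenyl)prop-2-en-1-one F4. The free O1 hydroxyl then adds to the enaminone carbon and dimethylamine is lost, which closes ring C directly at the isoflavone stage and gives 13.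

Step 7. The lithium enolate may expel the O1 phenoxide from C2 (β-elimination that opens ring C) faster than it is trapped at sulfur, or the elimination of the sulfilimine may stall. The fallback avoids a free enolate and uses a Saegusa–Ito oxidation. It sets out from 10 and returns at 13. Soft enolisation (Me3SiOTf, Et3N, CH2Cl2, 0 °C) should give 8-methoxy-3-(4-methoxyphenyl)-7-(3-methylbut-2-enyloxy)-4-(trimethylsilyloxy)-2H-chromene F5. Pd(OAc)2 (1.1 equiv) in MeCN at rt then palladates C3, and β-hydride elimination from C2 gives the C2=C3 bond of 13. Quinone oxidants are avoided because they cleave prenyl ethers.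

Step 1. Alkylation may spread over O3 and O4, go on to dialkylation, or turn to C-prenylation of the ambident phenoxide, and the catecholate may autoxidise. The fallback replaces phenoxide alkylation by activation of the alcohol under neutral conditions. It sets out from 1 and returns at 3. It is a Mitsunobu etherification with 3-methylbut-2-en-1-ol, PPh3 and diisopropyl azodicarboxylate in THF at 0 °C. Only the most acidic hydroxyl (on C4) should protonate the betaine, and no phenoxide is present. No new compound is made on the way.

**Further compounds**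

F1 | step 6 | 2-hydroxy-3-methoxy-4-(3-methylbut-2-enyloxy)benzaldehyde | O=Cc1ccc(OCC=C(C)C)c(OC)c1O
F2 | step 6 | 1-[2-hydroxy-3-methoxy-4-(3-methylbut-2-enyloxy)phenyl]-2-(4-methoxyphenyl)ethanol, racemic | COc1ccc(CC(O)c2ccc(OCC=C(C)C)c(OC)c2O)cc1
F3 | step 6 | 1-[2-hydroxy-3-methoxy-4-(3-methylbut-2-enyloxy)phenyl]-2-(4-methoxyphenyl)ethanone | COc1ccc(CC(=O)c2ccc(OCC=C(C)C)c(OC)c2O)cc1
F4 | step 6 | 3-(dimethylamino)-1-[2-hydroxy-3-methoxy-4-(3-methylbut-2-enyloxy)phenyl]-2-(4-methoxyphenyl)prop-2-en-1-one | COc1ccc(C(=CN(C)C)C(=O)c2ccc(OCC=C(C)C)c(OC)c2O)cc1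
F5 | step 7 | 8-methoxy-3-(4-methoxyphenyl)-7-(3-methylbut-2-enyloxy)-4-(trimethylsilyloxy)-2H-chromene | COc1ccc(C2=C(O[Si](C)(C)C)c3ccc(OCC=C(C)C)c(OC)c3OC2)cc1
F0 | step 1 | none | none
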